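**Retrosynthetic overview**
- The target is opened at C12–C13: a primary C12 iodide is joined to the γ-carbon of a sparteine-complexed α-lithio N-Boc-N-aryl crotylamine. This chiral homoenolate equivalent makes the future β-carbon of the acid nucleophilic and sets C13; the Z-enecarbamate formed is a masked aldehyde, oxidised to the C15 acid.
- The iodide comes from a C13 acid by iododecarboxylation, and the acid from an isopropyl ketone by Baeyer–Villiger oxidation and saponification.
- The 8(17)-methylene comes from an enal by reductive 1,3-transposition through its tosylhydrazone.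
- The keto-enal comes from methyl abietate by cleavage of the 13(14)-alkene. No ring is built: rings A and B, with C4, C5, C9 and C10, are taken intact from the resin acid, and ring C is opened.

Assumption: the SMILES is read as (4R,5R,9S,10R,13R), i.e. the ring stereocentres of natural abietic acid (4α-CO2Me, 4β-CH3, 5α-H, 9α-H, 10β-CH3) plus 13R; methyl abietate is bought as the pure ester (otherwise abietic acid, MeI, K2CO3).

Step 1
Reactants: 1 methyl abietate (methyl abieta-7,13-dien-18-oate)
Product: 3 methyl 13,14-dioxo-13,14-secoabiet-7-en-18-oate, via ozonide 2 (not isolated)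
Conditions: O3 (1.0 equiv), CH2Cl2, −78 °C; then Me2S, −78 °C to rt
Reagents that add atoms: ozone, [O-][O+]=O
Why: Ozonolysis with reductive work-up; electrophilic oxidants attack the more electron-rich 13(14)-alkene at the isopropyl end of the diene first and the resulting enal is deactivated towards more ozone, and no stereocentre is made, so C4, C5, C9 and C10 are those of abietic acid.

Step 2
Reactants: 3 methyl 13,14-dioxo-13,14-secoabiet-7-en-18-oate
Product: 6 methyl 13-oxo-13,14-secoabiet-8(14)-en-18-oate, via tosylhydrazone 4 (not isolated), via allylic diazene 5 (not isolated)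
Conditions: TsNHNH2 (1.05 equiv), EtOH, rt; then catecholborane, CHCl3, 0 °C; then NaOAc·3H2O, reflux
Reagents that add atoms: none
Why: Kabalka reduction of an α,β-unsaturated tosylhydrazone (the aldehyde condenses far faster than the hindered isopropyl ketone): hydride adds to C=N, loss of sulfinate gives the allylic diazene, and its retro-ene loss of N2 puts H on C7 and moves the double bond to the exocyclic 8(17) position without touching C9.

Step 3
Reactants: 6 methyl 13-oxo-13,14-secoabiet-8(14)-en-18-oate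
Product: 8 18-methoxy-18-oxo-14,15,16-trinorlabd-8(17)-en-13-oic acid, via isopropyl ester 7 (not isolated)
Conditions: (Me3SiO)2, TMSOTf (10 mol %), 2,6-di-tert-butylpyridine, CH2Cl2, −40 °C; then LiOH, THF/MeOH/H2O, rt; HCl to pH 3
Reagents that add atoms: lithium hydroxide, [Li+].[OH-]
Why: Baeyer–Villiger oxidation with bis(trimethylsilyl) peroxide, an aprotic peroxide that does not epoxidise C=C bonds, with migration of the secondary isopropyl group in preference to the primary CH2; the unhindered isopropyl ester is then saponified (the inserted oxygen leaves with propan-2-ol) while the methyl ester on quaternary C4 is inert.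

Step 4
Reactants: 8 18-methoxy-18-oxo-14,15,16-trinorlabd-8(17)-en-13-oic acid
Product: 10 methyl 12-iodo-13,14,15,16-tetranorlabd-8(17)-en-18-oate, via Barton ester 9 (not isolated)
Conditions: 1-hydroxypyridine-2(1H)-thione, DCC, DMAP (cat.), CH2Cl2, 0 °C to rt, dark; then CHI3, PhH, hν (W lamp), reflux
Reagents that add atoms: iodoform, IC(I)I
Why: Barton decarboxylative iodination: the thiohydroxamate ester fragments in a radical chain to the primary C12 radical, which takes iodine from CHI3 faster than the disfavoured 4-exo or 5-endo closure onto the 8(17)-alkene.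

Step 5
Reactants: 11 tert-butyl N-(4-methoxyphenyl)carbamate; 12 (E)-1-bromobut-2-ene
Product: 13 tert-butyl N-[(2E)-but-2-en-1-yl]-N-(4-methoxyphenyl)carbamate
Conditions: NaH, DMF, 0 °C to rt
Reagents that add atoms: none
Why: N-Alkylation (SN2) of the sodium carbamate with the primary allylic bromide, with the E geometry of 12 retained.

Step 6
Reactants: 13 tert-butyl N-[(2E)-but-2-en-1-yl]-N-(4-methoxyphenyl)carbamate; 10 methyl 12-iodo-13,14,15,16-tetranorlabd-8(17)-en-18-oate
Product: 15 methyl (13R,14Z)-15-[(tert-butoxycarbonyl)(4-methoxyphenyl)amino]labda-8(17),14-dien-18-oate, via lithio carbamate 14 (not isolated)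
Conditions: 13 (1.3 equiv), n-BuLi, (+)-sparteine, PhMe, −78 °C, 1 h; then 10, −78 to −40 °C
Reagents that add atoms: none
Why: Sparteine-mediated α-lithiation of an N-Boc-N-aryl allylamine (Beak-type asymmetric homoenolate equivalent) gives a configurationally stable organolithium that attacks the primary iodide through its γ-carbon anti to lithium (anti-SE2′), so that C12 and the future β-carbon C13 of the acid, both acceptor carbons in ordinary synthons, are joined, C13 (R) is set under ligand control and the Z-enecarbamate is a masked aldehyde; the ester on quaternary C4 is inert at −78 °C.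

Step 7
Reactants: 15 methyl (13R,14Z)-15-[(tert-butoxycarbonyl)(4-methoxyphenyl)amino]labda-8(17),14-dien-18-oate
Product: 17 (13R)-18-methoxy-18-oxolabd-8(17)-en-15-oic acid, via aldehyde 16 (not isolated)
Conditions: 1 M HCl, THF, 0 °C to rt; then NaClO2, NaH2PO4, 2-methyl-2-butene, t-BuOH/H2O, rt
Reagents that add atoms: water, O; sodium chlorite NaClO2, [Na+].[O-]Cl=O
Why: Acid hydrolysis of the enecarbamate releases the aldehyde and carbamate 11, and Pinnick oxidation with a hypochlorite scavenger gives the acid without touching the exocyclic alkene; C13, β to the carbonyl, cannot epimerise.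

**Compound list**
1 | methyl abietate (methyl abieta-7,13-dien-18-oate) | CC(C)C1=CC2=CC[C@@H]3[C@@]([C@H]2CC1)(CCC[C@@]3(C)C(=O)OC)C | starting material
2 | 13,14-ozonide of 1 (1,2,4-trioxolane bridging C13 and C14, mixture at these two carbons) | CC(C)C12CC[C@H]3C(=CC[C@@H]4[C@]3(C)CCC[C@@]4(C)C(=O)OC)C(O1)OO2 | intermediate
3 | methyl 13,14-dioxo-13,14-secoabiet-7-en-18-oate (keto-enal, 9α-H) | O=CC1=CC[C@@H]2[C@](C)(CCC[C@@]2(C)C(=O)OC)[C@H]1CCC(=O)C(C)C | intermediate
4 | C14 (E)-tosylhydrazone of 3 | Cc1ccc(cc1)S(=O)(=O)N/N=C/C1=CC[C@@H]2[C@](C)(CCC[C@@]2(C)C(=O)OC)[C@H]1CCC(=O)C(C)C | intermediate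
5 | methyl 14-diazenyl-13-oxo-13,14-secoabiet-7-en-18-oate (allylic diazene) | N=NCC1=CC[C@@H]2[C@](C)(CCC[C@@]2(C)C(=O)OC)[C@H]1CCC(=O)C(C)C | intermediate
6 | methyl 13-oxo-13,14-secoabiet-8(14)-en-18-oate (exocyclic methylene, 9α-H) | C=C1CC[C@@H]2[C@](C)(CCC[C@@]2(C)C(=O)OC)[C@H]1CCC(=O)C(C)C | intermediate
7 | 18-methyl 13-propan-2-yl 14,15,16-trinorlabd-8(17)-ene-13,18-dioate | C=C1CC[C@@H]2[C@](C)(CCC[C@@]2(C)C(=O)OC)[C@H]1CCC(=O)OC(C)C | intermediate
8 | 18-methoxy-18-oxo-14,15,16-trinorlabd-8(17)-en-13-oic acid | C=C1CC[C@@H]2[C@](C)(CCC[C@@]2(C)C(=O)OC)[C@H]1CCC(=O)O | intermediate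
9 | 2-thioxopyridin-1(2H)-yl ester of 8 (Barton ester) | C=C1CC[C@@H]2[C@](C)(CCC[C@@]2(C)C(=O)OC)[C@H]1CCC(=O)On1ccccc1=S | intermediate
10 | methyl 12-iodo-13,14,15,16-tetranorlabd-8(17)-en-18-oate | C=C1CC[C@@H]2[C@](C)(CCC[C@@]2(C)C(=O)OC)[C@H]1CCI | intermediate
11 | tert-butyl N-(4-methoxyphenyl)carbamate | COc1ccc(NC(=O)OC(C)(C)C)cc1 | starting material
12 | (E)-1-bromobut-2-ene | C/C=C/CBr | starting material
13 | tert-butyl N-[(2E)-but-2-en-1-yl]-N-(4-methoxyphenyl)carbamate | C/C=C/CN(C(=O)OC(C)(C)C)c1ccc(OC)cc1 | intermediate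
14 | α-lithio derivative of 13 as its (+)-sparteine complex (configuration at C–Li as drawn, the one that gives 13R by anti attack) | C/C=C/[C@H]([Li])N(C(=O)OC(C)(C)C)c1ccc(OC)cc1 | intermediate
15 | methyl (13R,14Z)-15-[(tert-butoxycarbonyl)(4-methoxyphenyl)amino]labda-8(17),14-dien-18-oate | C=C1CC[C@@H]2[C@](C)(CCC[C@@]2(C)C(=O)OC)[C@H]1CC[C@@H](C)/C=C\N(C(=O)OC(C)(C)C)c1ccc(OC)cc1 | intermediate
16 | methyl (13R)-15-oxolabd-8(17)-en-18-oate | C=C1CC[C@@H]2[C@](C)(CCC[C@@]2(C)C(=O)OC)[C@H]1CC[C@@H](C)CC=O | intermediate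
17 | (13R)-18-methoxy-18-oxolabd-8(17)-en-15-oic acid, (4R,5R,9S,10R,13R) | C=C1CC[C@@H]2[C@](C)(CCC[C@@]2(C)C(=O)OC)[C@H]1CC[C@@H](C)CC(=O)O | target

**Step count**
Total: 7 steps. Longest linear sequence: 6 steps (1, 2, 3, 4, 6, 7) from methyl abietate.

**Three steps most likely to fail**

Step 6. The risks are γ- versus α-attack, E2 of the iodide, and the level and sense of induction with a 3-methyl rather than 3-aryl allylamine. I have not verified which sense (+)-sparteine gives in this series; if the first run gives 13S, the antipodal organolithium is reached with the same ligand by stannylation (Me3SnCl) and tin–lithium exchange. The fallback sets out from 10 and comes back at 17, and supplies the nucleophilic β-carbon as an alkenylboron instead. Methyl (2Z)-3-(4,4,5,5-tetramethyl-1,3,2-dioxaborolan-2-yl)but-2-enoate F1 is made from methyl but-2-ynoate (B2pin2, CuCl, NaOt-Bu, Xantphos, MeOH). Alkyl–alkenyl Suzuki coupling of 10 with it (Pd(OAc)2, PCy3, K3PO4·H2O) gives dimethyl (13E)-labda-8(17),13-diene-15,18-dioate F2 with retention of geometry. Copper hydride conjugate reduction (Cu(OAc)2·H2O, the DTBM-SEGPHOS antipode selected for 13R, PMHS, t-BuOH, PhMe), to which the exocyclic alkene is inert, gives dimethyl (13R)-labd-8(17)-ene-15,18-dioate F3. LiOH (THF/H2O, rt) then cleaves only the unhindered C15 ester to give 17.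

Step 3. The Baeyer–Villiger oxidation runs beside an acid-sensitive, epoxidisable exocyclic alkene, and acyclic ketones react slowly with this reagent. The fallback sets out from 1 and comes back at 8; it removes the isopropyl group before the alkene exists. Ozonolysis of 1 in CH2Cl2/MeOH traps the C13 carbonyl oxide as the α-methoxy hydroperoxide F4. FeSO4·7H2O and Cu(OAc)2 fragment it, with loss of the isopropyl radical as propene, to dimethyl 14-oxo-13,14-seco-15,16,17-trinorabiet-7-ene-13,18-dioate F5. The transposition of step 2, through the tosylhydrazone F6 and the allylic diazene F7, gives dimethyl 14,15,16-trinorlabd-8(17)-ene-13,18-dioate F8. LiOH cleaves its unhindered ester to give 8.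

Step 4. The radical iododecarboxylation runs beside an alkene and gives a light-sensitive primary iodide. The fallback sets out from 8 and comes back at 17; it uses the acid directly as the electrophile. N-Hydroxyphthalimide and DIC give the redox-active ester F9. Nickel-hydride hydroalkylation of purchased N-phenylbut-3-enamide (NiBr2(dme), chiral bis(oxazoline), (MeO)2MeSiH, KF) should add Ni–H across the terminal alkene to an O-chelated β-nickel amide, a catalytic homoenolate, which captures the C12 radical to give the (13R)-anilide F10. This enantioselective, proximal-selective form with a redox-active ester is an extrapolation and would need screening. Boc2O/DMAP followed by LiOH/H2O2 then cleaves it through the N-Boc anilide F11 to give 17.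

**Further compounds**
F1 | step 6 | methyl (2Z)-3-(4,4,5,5-tetramethyl-1,3,2-dioxaborolan-2-yl)but-2-enoate | C/C(B1OC(C)(C)C(C)(C)O1)=C\C(=O)OC
F2 | step 6 | dimethyl (13E)-labda-8(17),13-diene-15,18-dioate | C=C1CC[C@@H]2[C@](C)(CCC[C@@]2(C)C(=O)OC)[C@H]1CC/C(C)=C/C(=O)OC
F3 | step 6 | dimethyl (13R)-labd-8(17)-ene-15,18-dioate | C=C1CC[C@@H]2[C@](C)(CCC[C@@]2(C)C(=O)OC)[C@H]1CC[C@@H](C)CC(=O)OC
F4 | step 3 | methyl 13-hydroperoxy-13-methoxy-14-oxo-13,14-secoabiet-7-en-18-oate (mixture at C13) | O=CC1=CC[C@@H]2[C@](C)(CCC[C@@]2(C)C(=O)OC)[C@H]1CCC(OC)(OO)C(C)C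
F5 | step 3 | dimethyl 14-oxo-13,14-seco-15,16,17-trinorabiet-7-ene-13,18-dioate | O=CC1=CC[C@@H]2[C@](C)(CCC[C@@]2(C)C(=O)OC)[C@H]1CCC(=O)OC
F6 | step 3 | C14 (E)-tosylhydrazone of F5 | Cc1ccc(cc1)S(=O)(=O)N/N=C/C1=CC[C@@H]2[C@](C)(CCC[C@@]2(C)C(=O)OC)[C@H]1CCC(=O)OC
F7 | step 3 | dimethyl 14-diazenyl-13,14-seco-15,16,17-trinorabiet-7-ene-13,18-dioate | N=NCC1=CC[C@@H]2[C@](C)(CCC[C@@]2(C)C(=O)OC)[C@H]1CCC(=O)OC
F8 | step 3 | dimethyl 14,15,16-trinorlabd-8(17)-ene-13,18-dioate | C=C1CC[C@@H]2[C@](C)(CCC[C@@]2(C)C(=O)OC)[C@H]1CCC(=O)OC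
F9 | step 4 | 1,3-dioxoisoindolin-2-yl ester of 8 | C=C1CC[C@@H]2[C@](C)(CCC[C@@]2(C)C(=O)OC)[C@H]1CCC(=O)ON1C(=O)c2ccccc2C1=O
F10 | step 4 | methyl (13R)-15-oxo-15-(phenylamino)labd-8(17)-en-18-oate | C=C1CC[C@@H]2[C@](C)(CCC[C@@]2(C)C(=O)OC)[C@H]1CC[C@@H](C)CC(=O)Nc1ccccc1
F11 | step 4 | methyl (13R)-15-[(tert-butoxycarbonyl)(phenyl)amino]-15-oxolabd-8(17)-en-18-oate | C=C1CC[C@@H]2[C@](C)(CCC[C@@]2(C)C(=O)OC)[C@H]1CC[C@@H](C)CC(=O)N(C(=O)OC(C)(C)C)c1ccccc1
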